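All runs are simulated for substances that don't exist, and the scatter is random.

In time you can watch the ochre flask stop: its target reading peaks at 9.2 % at 15.0 min and has fallen to 7.4 % at 40.0 min, while trapped intermediate reads 0.9 %, nearly all of the 0.900 % that the catalyst charge amounts to.

| flask | starting material | second substrate | reagent | capture agent | free catalyst | remark | time |
|---|---|---|---|---|---|---|---|
| ochre | 0.10 M | 0.10 M | 0.12 M | 0.030 M | 0.90 mM | run made earlier |  |
| violet | 0.10 M | 0.20 M | 0.12 M | 0.030 M | 0.90 mM | run made earlier |  |
| spring | 0.10 M | 0.100 M | 0.120 M (fed, over 32.0 min) | 0.0300 M | 0.90 mM | a stirred flask in which reagent is dosed at a steady rate over 32.0 min without added volume, worked up at 40 min | 40 min |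
| winter | 0.10 M | 0.100 M | 0.120 M | 0.0300 M | 0.90 mM | a single well-mixed tank run continuously and read at steady state, 40 min in it on average |  |
| summer | 0.10 M | 0.100 M | 0.120 M | 0.0300 M | 0.90 mM | a closed flask charged with all of it at once and left for 40 min | 40 min |
| dawn | 0.10 M (fed, over 32.0 min) | 0.100 M | 0.120 M | 0.0300 M | 0.90 mM | all but starting material at the start; starting material goes in evenly over 32.0 min, the run ends at 40 min | 40 min |

- ochre (time / min: target / %, trapped intermediate / %): 3.00: 3.9, 0.3; 8.00: 6.9, 0.3; 15.0: 9.2, 1.2; 40.0: 7.4, 0.9
- violet (time / min: target / %, trapped intermediate / %): 0.667: 0.8, 0.2; 1.33: 1.6, 0.2; 3.00: 3.2, 0; 8.00: 6.0, 0.7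

(standard deviation of a reading: 0.3 percentage points)

- the stated concentrations are those of everything mixed, before any reaction; amounts are the same in each set-up
- steps under discussion: starting material + free catalyst <-> catalyst intermediate A; reagent + catalyst intermediate A -> free catalyst + target; second substrate + free catalyst <-> catalyst intermediate B; reagent + catalyst intermediate B -> free catalyst + second product; catalyst intermediate A + capture agent -> trapped intermediate; reagent + target -> over-reaction product
- the feed brings no volume worth counting
- the earlier runs were made in a closed, stirred flask

* the set-up with the highest share of target in all that became target or trapped intermediate or over-reaction product, at the outlet or at the end ("none" if the first two lie within 2 percentage points) (spring / winter / summer / dawn / none)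
* share of target in all that became target or trapped intermediate or over-reaction product, at the outlet or at the end, spring
* share of target in all that became target or trapped intermediate or over-reaction product, at the outlet or at the end, winter
* share of target in all that became target or trapped intermediate or over-reaction product, at the outlet or at the end, summer
* share of target in all that became target or trapped intermediate or over-reaction product, at the outlet or at the end, dawn

So write the balance of the catalyst, the smallest charge. Catalyst intermediate A has two exits: reagent sends it on to target and free catalyst, capture agent sends it to trapped intermediate. The target made per catalyst lost, the turnover number, therefore goes with c(reagent)/c(capture agent). The ochre readings, at a charged ratio of 4.00, give a turnover factor of 2.56, the highest target reading divided by the last trapped intermediate reading, for each unit of that ratio. Over-reaction product is not among the ochre readings, so this factor counts standing target and leaves out target that has gone on to over-reaction product.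

You use it like this. In spring reagent goes in evenly, so up to 15.0 min the ratio averages 0.938, and my reckoning gives 2.40 standing target per trapped intermediate, fewer than the 10.2 of a flask with its reagent all in at the start. Dawn has that full ratio from the start and makes its target along the feed, so that target stands less time beside reagent. I put dawn first and spring last.

The forecast names dawn, with spring 56 %, winter 60 %, summer 60 % and dawn 67 %, and says of spring: “low reagent early means capture wins”.

The simulation gives dawn: spring 37.5 %, winter 52.6 %, summer 52.3 %, dawn 65.1 %.

    starting material + free catalyst ⇌ catalyst intermediate A (K = 32.0 M⁻¹, k = 0.660 M⁻¹ s⁻¹)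
    reagent + catalyst intermediate A → free catalyst + target (k = 2.50 M⁻¹ s⁻¹)
    second substrate + free catalyst ⇌ catalyst intermediate B (K = 15.0 M⁻¹, k = 1.40 M⁻¹ s⁻¹)
    reagent + catalyst intermediate B → free catalyst + second product (k = 0.720 M⁻¹ s⁻¹)
    catalyst intermediate A + capture agent → trapped intermediate (k = 0.580 M⁻¹ s⁻¹)
    reagent + target → over-reaction product (k = 0.00340 M⁻¹ s⁻¹)

Spring at 40.0 min holds target 0.915 % and over-reaction product 0.625 % beside trapped intermediate 0.899 %, so 1.71 target were made per trapped intermediate, over-reaction product counted. The neighbour of spring charged with 0.30 M of reagent raises the mean ratio in step, so the turnover factor gives it 5.99. That neighbour holds target 1.71 % and over-reaction product 3.45 % with 98.4 % of its catalyst trapped, which makes 5.83 per trapped intermediate.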